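**Retrosynthetic overview**

1. The target is read as the (2S,3R,4R)-oxolane (ring atoms O1, C2 aryl, C3 CH2OH, C4 trimethoxybenzyl, C5): the aryl group is trans to the hydroxymethyl group, and the hydroxymethyl group is cis to the benzyl group.
2. The C2–aryl bond is made last, by a redox-relay Heck–Matsuda arylation of the enol ether alcohol [(R)-4-(3,4,5-trimethoxybenzyl)-4,5-dihydrofuran-3-yl]methanol with 3,4,5-trimethoxybenzenediazonium tetrafluoroborate; the aldehyde formed is reduced back to the alcohol.
3. Enabling feature: O1 makes C2=C3 of the precursor an enol ether, so the aryl group goes to C2; the exocyclic hydroxymethyl carbon on C3 is the hydride donor that ends the relay; the C4 benzyl group blocks one ring face, so anti approach plus syn addition gives the 2,3-trans-3,4-cis pattern.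
4. The oxolane ring (as its 4,5-dihydro form) comes from an acyl-lactone rearrangement of the α-formyl derivative of (R)-4-(3,4,5-trimethoxybenzyl)butyrolactone, in which the lactone ring oxygen becomes O1.
5. Ring order: a temporary butyrolactone ring first (auxiliary-controlled alkylation, reduction, lactonisation), then the ring switch to the dihydrofuran; both benzene rings are bought.

Key step: step 8

**Step 1**
Reactants: 1 3-(3,4,5-trimethoxyphenyl)propanoic acid; 2 (S)-4-benzyloxazolidin-2-one
Product: 4 (S)-4-benzyl-3-[3-(3,4,5-trimethoxyphenyl)propanoyl]oxazolidin-2-one, via mixed pivalic anhydride 3 (not isolated)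
Conditions: Me3CCOCl, Et3N, THF, −20 °C; then 2, LiCl, −20 °C to rt
Reagents that add atoms: none
Why: Mixed-anhydride N-acylation of the oxazolidinone (attachment of the Evans auxiliary) activates only the carboxyl group and forms no stereocentre.

**Step 2**
Reactants: 4 (S)-4-benzyl-3-[3-(3,4,5-trimethoxyphenyl)propanoyl]oxazolidin-2-one; 5 tert-butyl bromoacetate
Product: 7 tert-butyl (R)-3-[(S)-4-benzyl-2-oxooxazolidine-3-carbonyl]-4-(3,4,5-trimethoxyphenyl)butanoate, via sodium enolate 6 (not isolated)
Conditions: NaN(SiMe3)2, THF, −78 °C; then 5, −78 to −40 °C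
Reagents that add atoms: none
Why: Evans asymmetric alkylation, in which the chelated sodium (Z)-enolate is alkylated on the face opposite the benzyl group of the auxiliary, should set the new stereocentre as R.

**Step 3**
Reactants: 7 tert-butyl (R)-3-[(S)-4-benzyl-2-oxooxazolidine-3-carbonyl]-4-(3,4,5-trimethoxyphenyl)butanoate
Product: 9 (R)-4-(3,4,5-trimethoxybenzyl)dihydrofuran-2(3H)-one, via hydroxy ester 8 (not isolated)
Conditions: LiBH4, MeOH (1 equiv), THF, 0 °C; aqueous work-up; then CF3CO2H, CH2Cl2, rt
Reagents that add atoms: none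
Why: LiBH4 should reduce the activated imide carbonyl selectively over the tert-butyl ester (reductive auxiliary cleavage), and acid then closes the γ-hydroxy tert-butyl ester to the lactone with loss of 2-methylpropene, the stereocentre being untouched.

**Step 4**
Reactants: 9 (R)-4-(3,4,5-trimethoxybenzyl)dihydrofuran-2(3H)-one; 10 ethyl formate
Product: 12 (R)-3-(hydroxymethylene)-4-(3,4,5-trimethoxybenzyl)dihydrofuran-2(3H)-one, via sodium enolate 11 (not isolated)
Conditions: NaH, EtOH (cat.), THF, 0 °C to rt; then aq. HCl to pH 3
Reagents that add atoms: none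
Why: Crossed Claisen condensation (α-formylation) of the lactone enolate with the non-enolisable formate is driven by formation of the stabilised enolate of the β-dicarbonyl product, and C4 is not acidic and keeps its configuration.

**Step 5**
Reactants: 12 (R)-3-(hydroxymethylene)-4-(3,4,5-trimethoxybenzyl)dihydrofuran-2(3H)-one
Product: 14 methyl (R)-4-(3,4,5-trimethoxybenzyl)-4,5-dihydrofuran-3-carboxylate, via cyclic acetal ester 13 (not isolated)
Conditions: HCl (1.25 M in MeOH), rt; evaporate; then TsOH·H2O (5 mol %), toluene, reflux over 4 Å molecular sieves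
Reagents that add atoms: methanol, CO
Why: Acyl-lactone rearrangement, in which acid methanolysis opens the lactone and the freed C5 hydroxyl closes on the formyl carbon (5-exo-trig) to the cyclic acetal ester, followed by acid-catalysed loss of methanol, should give the push-pull enol ether ester without touching C4.

**Step 6**
Reactants: 14 methyl (R)-4-(3,4,5-trimethoxybenzyl)-4,5-dihydrofuran-3-carboxylate
Product: 15 [(R)-4-(3,4,5-trimethoxybenzyl)-4,5-dihydrofuran-3-yl]methanol
Conditions: iBu2AlH (2.5 equiv), CH2Cl2, −78 °C; aq. potassium sodium tartrate; chromatography on Et3N-deactivated silica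
Reagents that add atoms: none
Why: iBu2AlH should effect 1,2-reduction of the vinylogous carbonate ester to the allylic alcohol (ester-to-alcohol hydride reduction), and the acid-labile enol ether survives a work-up kept basic.

**Step 7**
Reactants: 16 3,4,5-trimethoxyaniline
Product: 17 3,4,5-trimethoxybenzenediazonium tetrafluoroborate
Conditions: NaNO2, HBF4 (48% aq.), H2O, 0 °C; filter, wash with cold Et2O
Reagents that add atoms: sodium nitrite, [Na+].[O-]N=O; tetrafluoroboric acid, [H+].F[B-](F)(F)F
Why: Diazotisation of the aniline with nitrous acid in aqueous HBF4 should give the arenediazonium tetrafluoroborate, which precipitates and can be dried and stored cold.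

**Step 8**
Reactants: 15 [(R)-4-(3,4,5-trimethoxybenzyl)-4,5-dihydrofuran-3-yl]methanol; 17 3,4,5-trimethoxybenzenediazonium tetrafluoroborate
Product: 18 (2S,3S,4R)-4-(3,4,5-trimethoxybenzyl)-2-(3,4,5-trimethoxyphenyl)tetrahydrofuran-3-carbaldehyde
Conditions: 17 (1.3 equiv), Pd2(dba)3 (3 mol %), 2-(4,4-dimethyl-4,5-dihydro-1,3-oxazol-2-yl)pyridine (8 mol %), 2,6-di-tert-butyl-4-methylpyridine (1.5 equiv), DMF, 0 °C to rt
Reagents that add atoms: none
Why: Zerovalent palladium adds oxidatively to 17 with loss of N2, and the cationic arylpalladium species binds C2=C3 of the enol ether on the face opposite the C4 benzyl group and inserts syn, the aryl group going to C2 and palladium to C3; syn β-hydride elimination from the exocyclic carbinol carbon, re-insertion that returns the hydride to C3 on the face palladium had held, and loss of the hydroxyl proton then release the aldehyde and zerovalent palladium. The closest known reaction types are the Heck–Matsuda arylation of 2,3-dihydrofurans at the oxygen-bearing carbon and the redox-relay Heck arylation of alkenols and enol ethers. No ring is closed in this step. C2 is set by substrate control (approach anti to the C4 substituent), and C3 by the stereospecific syn carbopalladation and hydride return, which together leave the formyl group trans to the aryl group and cis to the benzyl group. The step needs aryl transfer to C2 and not C3, and hydride loss toward the carbinol and not toward C4–H: the first is secured by O1 (enol ether polarisation) together with the unsubstituted C2 and the proximal hydroxyl, the second by the hydroxymethyl group as the only irreversible hydride sink and by the bidentate N,N ligand that keeps the palladium hydride bound during the walk.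

**Step 9**
Reactants: 18 (2S,3S,4R)-4-(3,4,5-trimethoxybenzyl)-2-(3,4,5-trimethoxyphenyl)tetrahydrofuran-3-carbaldehyde
Product: 19 [(2S,3R,4R)-4-(3,4,5-trimethoxybenzyl)-2-(3,4,5-trimethoxyphenyl)tetrahydrofuran-3-yl]methanol (CNP0321241.1)
Conditions: NaBH4, MeOH, 0 °C (crude 18 used at once)
Reagents that add atoms: none
Why: Borohydride reduction of the aldehyde to the primary alcohol is fast at 0 °C, so the epimerisable C3 centre next to the carbonyl should be preserved, and no new stereocentre arises.

**Compound list**

1 | 3-(3,4,5-trimethoxyphenyl)propanoic acid | COc1cc(CCC(=O)O)cc(OC)c1OC | starting material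
2 | (S)-4-benzyloxazolidin-2-one | O=C1OC[C@H](Cc2ccccc2)N1 | starting material
3 | 3-(3,4,5-trimethoxyphenyl)propanoic pivalic anhydride | COc1cc(CCC(=O)OC(=O)C(C)(C)C)cc(OC)c1OC | intermediate
4 | (S)-4-benzyl-3-[3-(3,4,5-trimethoxyphenyl)propanoyl]oxazolidin-2-one | COc1cc(CCC(=O)N2[C@@H](Cc3ccccc3)COC2=O)cc(OC)c1OC | intermediate
5 | tert-butyl bromoacetate | CC(C)(C)OC(=O)CBr | starting material
6 | sodium (Z)-enolate of 4 | COc1cc(C/C=C(\[O-])N2[C@@H](Cc3ccccc3)COC2=O)cc(OC)c1OC.[Na+] | intermediate
7 | tert-butyl (R)-3-[(S)-4-benzyl-2-oxooxazolidine-3-carbonyl]-4-(3,4,5-trimethoxyphenyl)butanoate | COc1cc(C[C@H](CC(=O)OC(C)(C)C)C(=O)N2[C@@H](Cc3ccccc3)COC2=O)cc(OC)c1OC | intermediate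
8 | tert-butyl (R)-3-(hydroxymethyl)-4-(3,4,5-trimethoxyphenyl)butanoate | COc1cc(C[C@H](CC(=O)OC(C)(C)C)CO)cc(OC)c1OC | intermediate
9 | (R)-4-(3,4,5-trimethoxybenzyl)dihydrofuran-2(3H)-one | COc1cc(C[C@H]2COC(=O)C2)cc(OC)c1OC | intermediate
10 | ethyl formate | CCOC=O | starting material
11 | sodium [(R)-2-oxo-4-(3,4,5-trimethoxybenzyl)dihydrofuran-3(2H)-ylidene]methanolate | COc1cc(C[C@H]2COC(=O)C2=C[O-])cc(OC)c1OC.[Na+] | intermediate
12 | (R)-3-(hydroxymethylene)-4-(3,4,5-trimethoxybenzyl)dihydrofuran-2(3H)-one (enol form of the 3-formyl lactone, alkene geometry not assigned) | COc1cc(C[C@H]2COC(=O)C2=CO)cc(OC)c1OC | intermediate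
13 | methyl (4R)-2-methoxy-4-(3,4,5-trimethoxybenzyl)tetrahydrofuran-3-carboxylate (mixture at C2 and C3) | COc1cc(C[C@H]2COC(OC)C2C(=O)OC)cc(OC)c1OC | intermediate
14 | methyl (R)-4-(3,4,5-trimethoxybenzyl)-4,5-dihydrofuran-3-carboxylate | COc1cc(C[C@H]2COC=C2C(=O)OC)cc(OC)c1OC | intermediate
15 | [(R)-4-(3,4,5-trimethoxybenzyl)-4,5-dihydrofuran-3-yl]methanol | COc1cc(C[C@H]2COC=C2CO)cc(OC)c1OC | intermediate
16 | 3,4,5-trimethoxyaniline | COc1cc(N)cc(OC)c1OC | starting material
17 | 3,4,5-trimethoxybenzenediazonium tetrafluoroborate | COc1cc([N+]#N)cc(OC)c1OC.F[B-](F)(F)F | intermediate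
18 | (2S,3S,4R)-4-(3,4,5-trimethoxybenzyl)-2-(3,4,5-trimethoxyphenyl)tetrahydrofuran-3-carbaldehyde | COc1cc(C[C@H]2CO[C@H](c3cc(OC)c(OC)c(OC)c3)[C@H]2C=O)cc(OC)c1OC | intermediate
19 | [(2S,3R,4R)-4-(3,4,5-trimethoxybenzyl)-2-(3,4,5-trimethoxyphenyl)tetrahydrofuran-3-yl]methanol | COc1cc(C[C@H]2CO[C@H](c3cc(OC)c(OC)c(OC)c3)[C@H]2CO)cc(OC)c1OC | target

**Count**

Total step count: 9. Longest linear sequence: 8 steps (steps 1 to 6, 8 and 9); step 7 is a one-step side branch.

**Steps most likely to fail**

1. Step 8. The risks are: hydride loss toward C4 instead of the carbinol, which would erase the C4 stereocentre; release of the enol from palladium before the hydride returns, which would lose control at C3; acid-induced decomposition of the enol ether; and base-induced ring opening of the β-alkoxy aldehyde before reduction. The fallback makes the same C2–aryl bond by polar chemistry and sets out from 15. Silylation (tBuMe2SiCl, imidazole, DMF) should give the tert-butyldimethylsilyl ether F1. Dry HCl (1 equiv, Et2O, −78 °C) should add across the enol ether, the proton entering C3 anti to the benzyl group, to give the α-chloro ether F2, used in the flask. Commercial 3,4,5-trimethoxyphenylmagnesium bromide (THF, −78 to 0 °C) should then substitute chloride through the oxocarbenium ion, the aryl group entering C2 anti to both ring substituents, to give the silyl ether of the target F3. Bu4NF (THF) brings the sequence back to the route at 19.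

2. Step 5. The risks are incomplete loss of methanol, ring opening to the acyclic methoxyacrylate, and migration of the double bond toward C4 with loss of the stereocentre. The fallback introduces the one-carbon unit on a preformed enol ether and sets out from 9. iBu2AlH (CH2Cl2, −78 °C) should give the lactol F4. Dehydration (MeSO2Cl, Et3N, CH2Cl2, 0 °C to reflux) should give the dihydrofuran F5. Vilsmeier–Haack formylation (POCl3, DMF, 0 °C; aq. NaOAc) at the β-carbon of the enol ether should give the enal F6. Luche reduction (NaBH4, CeCl3·7H2O, MeOH, −40 °C) comes back to the route at 15, so that step 6 is bypassed as well.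

3. Step 6. The risks are hydrolysis or allylic transposition of the enol ether alcohol during the aluminium work-up, and competing 1,4-reduction. The fallback reverses the order of reduction and enol ether formation and sets out from 13, isolated after the first stage of step 5. LiAlH4 (THF, 0 °C) should give the acid-stable acetal alcohol F7. Me3SiOSO2CF3 with iPr2NEt (CH2Cl2, −20 °C to rt) should silylate the hydroxyl and eliminate methanol from the acetal to give the trimethylsilyl ether F8. K2CO3 in MeOH then comes back to the route at 15 under basic conditions only.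

**Further compounds**

F1 | step 8 | tert-butyldimethyl{[(R)-4-(3,4,5-trimethoxybenzyl)-4,5-dihydrofuran-3-yl]methoxy}silane | COc1cc(C[C@H]2COC=C2CO[Si](C)(C)C(C)(C)C)cc(OC)c1OC
F2 | step 8 | tert-butyl{[(3R,4R)-2-chloro-4-(3,4,5-trimethoxybenzyl)tetrahydrofuran-3-yl]methoxy}dimethylsilane (mixture at C2) | COc1cc(C[C@H]2COC(Cl)[C@H]2CO[Si](C)(C)C(C)(C)C)cc(OC)c1OC
F3 | step 8 | tert-butyldimethyl{[(2S,3R,4R)-4-(3,4,5-trimethoxybenzyl)-2-(3,4,5-trimethoxyphenyl)tetrahydrofuran-3-yl]methoxy}silane | COc1cc(C[C@H]2CO[C@H](c3cc(OC)c(OC)c(OC)c3)[C@H]2CO[Si](C)(C)C(C)(C)C)cc(OC)c1OC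
F4 | step 5 | (4R)-4-(3,4,5-trimethoxybenzyl)tetrahydrofuran-2-ol (mixture at C2) | COc1cc(C[C@H]2COC(O)C2)cc(OC)c1OC
F5 | step 5 | (R)-3-(3,4,5-trimethoxybenzyl)-2,3-dihydrofuran | COc1cc(C[C@H]2COC=C2)cc(OC)c1OC
F6 | step 5 | (R)-4-(3,4,5-trimethoxybenzyl)-4,5-dihydrofuran-3-carbaldehyde | COc1cc(C[C@H]2COC=C2C=O)cc(OC)c1OC
F7 | step 6 | [(4R)-2-methoxy-4-(3,4,5-trimethoxybenzyl)tetrahydrofuran-3-yl]methanol (mixture at C2 and C3) | COc1cc(C[C@H]2COC(OC)C2CO)cc(OC)c1OC
F8 | step 6 | trimethyl{[(R)-4-(3,4,5-trimethoxybenzyl)-4,5-dihydrofuran-3-yl]methoxy}silane | COc1cc(C[C@H]2COC=C2CO[Si](C)(C)C)cc(OC)c1OC
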